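**Plan**
- Retrosynthesis: after the five acetates, the two aryl C–O bonds at C6' (ring B) and C6'' (ring C) are cut first, then the two CH2–ring A bonds of the methylene bridges (C3 and C5 of ring A), and last the three aryl–acyl bonds.
- Enabling feature: in the target the hydroxyl on C6'/C6'' lies ortho to the acetyl or isobutyryl carbonyl on C5'/C5''. Without it each outer ring keeps a single aromatic C–H, directly beside that ketone, and ring A keeps none. Each outer ring is then a 2-methylresorcinol ketone whose free and hydrogen-bonded hydroxyls can be told apart.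
- Forward: no ring is built. Rings B and C come from 2-methylresorcinol (C-acylation, benzyl on the para oxygen, methyl on the chelated oxygen, debenzylation, Mannich base); ring A comes from phloroglucinol and the chiral acid chloride.
- Ring A is alkylated first by the ring B unit, then by the ring C unit; the trimer is peracetylated, hydroxylated twice under ketone direction, and deacetylated.
- Stereochemistry: the only stereocentre, (R) at C2 of the 2-methylbutanoyl chain, is bought with (R)-2-methylbutanoic acid. No step makes or breaks a bond at it, and strongly enolising conditions are avoided.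

Key step: step 13

Remark: ring A is numbered C1–C6 with the 2-methylbutanoyl group on C1. On ring B (acetyl) and ring C (isobutyryl), C1'/C1'' carries the bridge, C2'/C2'' the hydroxyl, C3'/C3'' the methyl, C4'/C4'' the methoxy group and C5'/C5'' the acyl group. (R)-2-Methylbutanoic acid is assumed to be available in high enantiomeric purity; the purity of 17 and 25 is to be checked on a chiral stationary phase.

**Route**

Step 1
Reactants: 1 methylresorcinol (2-methylbenzene-1,3-diol); 2 acetyl chloride
Product: 3 ring B dihydroxy ketone 1-(2,4-dihydroxy-3-methylphenyl)ethan-1-one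
Conditions: AlCl3 (2.5 equiv), PhNO2, 0 → 60 °C; ice/aq. HCl
Reagents that add atoms: none
Why: Friedel–Crafts acylation (O-acylation and Fries shift under AlCl3) enters at C4, the position ortho to one hydroxyl and para to the other, and the ketone formed deactivates the ring against a second acylation.

Step 2
Reactants: 3 ring B dihydroxy ketone
Product: 5 benzyl methyl diether 1-[4-(benzyloxy)-2-methoxy-3-methylphenyl]ethan-1-one, via monobenzyl ether 4 (not isolated)
Conditions: BnBr (1.0 equiv), K2CO3 (3 equiv), DMF, 25 °C; then MeI (3 equiv), 50 °C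
Reagents that add atoms: benzyl bromide, BrCc1ccccc1; iodomethane, CI
Why: Two-stage Williamson etherification in which the free para hydroxyl, more acidic and more accessible than the ortho hydroxyl held in a hydrogen bond to the ketone, takes the single equivalent of benzyl bromide at 25 °C, and the chelated oxygen is then methylated by excess MeI on warming.

Step 3
Reactants: 5 benzyl methyl diether
Product: 6 ring B phenol 1-(4-hydroxy-2-methoxy-3-methylphenyl)ethan-1-one
Conditions: H2 (1 atm), Pd/C (10 wt% Pd), EtOAc, 25 °C
Reagents that add atoms: none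
Why: Hydrogenolysis of a benzyl aryl ether over Pd/C at one atmosphere is faster than reduction of the electron-rich aryl ketone, so the para phenol should be freed while the methyl ether and the ketone stay.

Step 4
Reactants: 6 ring B phenol
Product: 7 ring B Mannich base 1-[5-(dimethylaminomethyl)-4-hydroxy-2-methoxy-3-methylphenyl]ethan-1-one
Conditions: aq. HCHO (37%), aq. Me2NH (40%), EtOH, 60 °C
Reagents that add atoms: formaldehyde, C=O; dimethylamine, CNC
Why: Phenol Mannich reaction in which the iminium ion attacks C5, the only open position ortho to the hydroxyl (and para to the methoxy group), whereas C6 is meta to both donors and should stay untouched.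

Step 5
Reactants: 1 methylresorcinol; 8 isobutyryl chloride (2-methylpropanoyl chloride)
Product: 9 ring C dihydroxy ketone 1-(2,4-dihydroxy-3-methylphenyl)-2-methylpropan-1-one
Conditions: AlCl3 (2.5 equiv), PhNO2, 0 → 60 °C; ice/aq. HCl
Reagents that add atoms: none
Why: The same Friedel–Crafts acylation as in step 1, the branched acid chloride again entering ortho to one hydroxyl and para to the other.

Step 6
Reactants: 9 ring C dihydroxy ketone
Product: 11 benzyl methyl diether 1-[4-(benzyloxy)-2-methoxy-3-methylphenyl]-2-methylpropan-1-one, via monobenzyl ether 10 (not isolated)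
Conditions: BnBr (1.0 equiv), K2CO3 (3 equiv), DMF, 25 °C; then MeI (3 equiv), 50 °C
Reagents that add atoms: benzyl bromide, BrCc1ccccc1; iodomethane, CI
Why: The same two-stage Williamson etherification as in step 2, the chelated ortho hydroxyl of the isobutyryl ketone reacting only in the second stage.

Step 7
Reactants: 11 benzyl methyl diether
Product: 12 ring C phenol 1-(4-hydroxy-2-methoxy-3-methylphenyl)-2-methylpropan-1-one
Conditions: H2 (1 atm), Pd/C (10 wt% Pd), EtOAc, 25 °C
Reagents that add atoms: none
Why: Benzyl ether hydrogenolysis as in step 3, selective for the O–benzyl bond over the hindered aryl ketone.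

Step 8
Reactants: 12 ring C phenol
Product: 13 ring C Mannich base 1-[5-(dimethylaminomethyl)-4-hydroxy-2-methoxy-3-methylphenyl]-2-methylpropan-1-one
Conditions: aq. HCHO (37%), aq. Me2NH (40%), EtOH, 60 °C
Reagents that add atoms: formaldehyde, C=O; dimethylamine, CNC
Why: Phenol Mannich reaction as in step 4, directed to C5 by the ortho hydroxyl and the para methoxy group, the ketone having only a hindered tertiary α-hydrogen that should not compete.

Step 9
Reactants: 14 (R)-2-methylbutanoic acid; 15 phloroglucinol (anhydrous)
Product: 17 ring A ketone (R)-2-methyl-1-(2,4,6-trihydroxyphenyl)butan-1-one, via acid chloride 16 (not isolated)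
Conditions: (COCl)2, DMF (cat.), CH2Cl2, 0 → 25 °C, concentrate; then 15, AlCl3 (3 equiv), PhNO2/CH2Cl2, 0 → 25 °C; ice/aq. HCl
Reagents that add atoms: none
Why: Base-free acid chloride formation followed by AlCl3-mediated Friedel–Crafts acylation of phloroglucinol is the standard entry to acylphloroglucinols, makes or breaks no bond at the stereocentre, and is run cold and without base so that the (R)-configuration should not be lost through enolisation.

Step 10
Reactants: 17 ring A ketone (3 equiv); 7 ring B Mannich base
Product: 19 ring A–ring B dimer (R)-1-[3-(5-acetyl-2-hydroxy-4-methoxy-3-methylbenzyl)-2,4,6-trihydroxyphenyl]-2-methylbutan-1-one, via ammonium iodide 18 (not isolated)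
Conditions: 7, MeI (1.5 equiv), THF, 25 °C, evaporate; then 17, iPr2NEt (1.2 equiv), MeCN, 50 °C, argon
Reagents that add atoms: none
Why: Quaternisation turns the Mannich base into a trimethylammonium salt that loses NMe3 under mild base to an ortho-quinone methide, to which the phloroglucinolate of 17 adds through carbon (Michael-type C-alkylation), the threefold excess of 17 holding the reaction at the mono-adduct and leaving unreacted 17 recoverable.

Step 11
Reactants: 19 ring A–ring B dimer; 13 ring C Mannich base
Product: 21 trimer pentaphenol (6',6''-dideoxy target), via ammonium iodide 20 (not isolated)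
Conditions: 13 (1.2 equiv), MeI (1.8 equiv), THF, 25 °C, evaporate; then 19, iPr2NEt (1.5 equiv), MeCN, 50 °C, argon
Reagents that add atoms: none
Why: The same quinone methide C-alkylation, now unambiguous because ring A of 19 has one nucleophilic carbon left (C5) and the C6'–H of ring B, meta to its hydroxyl and ortho to the ketone, is not nucleophilic.

Step 12
Reactants: 21 trimer pentaphenol
Product: 22 pentaacetate of trimer 21 (all five phenols acetylated; C6'–H and C6''–H still present)
Conditions: Ac2O (10 equiv), pyridine, DMAP (cat.), CH2Cl2, 0 → 25 °C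
Reagents that add atoms: acetic anhydride, CC(=O)OC(C)=O
Why: DMAP-catalysed acylation should esterify all five phenols, the hindered and hydrogen-bonded ones included, so that no free hydroxyl is left when the oxidant is applied.

Step 13
Reactants: 22 pentaacetate of trimer 21
Product: 24 pentaacetate of the target with free hydroxyls on C6' and C6'', via bis(trifluoroacetate) 23 (not isolated)
Conditions: Pd(OAc)2 (20 mol%), PhI(OCOCF3)2 (4 equiv), ClCH2CH2Cl, 80 °C; then H2O/THF, 25 °C
Reagents that add atoms: [bis(trifluoroacetoxy)iodo]benzene, O=C(OI(OC(=O)C(F)(F)F)c1ccccc1)C(F)(F)F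
Why: Each outer-ring ketone binds divalent palladium through its oxygen and delivers it to the one ortho C–H bond (C6'–H on ring B, C6''–H on ring C) by concerted metalation–deprotonation; PhI(OCOCF3)2 oxidises the five-membered palladacycle to tetravalent palladium, and C–O reductive elimination releases the aryl trifluoroacetate and divalent palladium, so that 23 forms after two such cycles. The closest known reaction is the palladium-catalysed, ketone-directed ortho-hydroxylation of aryl alkyl ketones with a hypervalent iodine or persulfate oxidant, applied here at two sites of one molecule. No ring is closed and no stereocentre is created; the (R)-centre beside the ring A ketone is a spectator, and the two-electron iodine oxidant in a non-acidic chlorinated solvent is preferred to persulfate in CF3CO2H because it should spare that centre, the acetates and the two diarylmethane CH2 groups. The selectivity needed is positional and is fixed by the substrate: ring A carries no aromatic hydrogen and its ketone has no ortho C–H, while on rings B and C the other ortho position of the ketone is occupied by the methoxy group. The five acetates keep every phenol out of reach of the oxidant and lower the electron density of all three rings, and each new oxygen stays masked as an electron-poor trifluoroacetate until water cleaves it selectively, the acetates being far slower to hydrolyse.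

Step 14
Reactants: 24 pentaacetate of the target
Product: 25 target CNP0169975.1
Conditions: HCl (0.5 M in MeOH, degassed), 40 °C, argon
Reagents that add atoms: none
Why: Acid-catalysed transesterification with methanol should cleave the five aryl acetates while leaving the aryl methyl ethers, the methylene bridges and the ketone α-stereocentre alone, and it avoids the alkaline conditions under which methylene-bridged phloroglucinols scramble and oxidise.

**Compound list**

1 | 2-methylbenzene-1,3-diol (2-methylresorcinol) | Cc1c(O)cccc1O | starting material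
2 | acetyl chloride | CC(=O)Cl | starting material
3 | 1-(2,4-dihydroxy-3-methylphenyl)ethan-1-one | CC(=O)c1ccc(O)c(C)c1O | intermediate
4 | 1-[4-(benzyloxy)-2-hydroxy-3-methylphenyl]ethan-1-one (not isolated) | CC(=O)c1ccc(OCc2ccccc2)c(C)c1O | intermediate
5 | 1-[4-(benzyloxy)-2-methoxy-3-methylphenyl]ethan-1-one | CC(=O)c1ccc(OCc2ccccc2)c(C)c1OC | intermediate
6 | 1-(4-hydroxy-2-methoxy-3-methylphenyl)ethan-1-one | CC(=O)c1ccc(O)c(C)c1OC | intermediate
7 | 1-[5-(dimethylaminomethyl)-4-hydroxy-2-methoxy-3-methylphenyl]ethan-1-one | CC(=O)c1cc(CN(C)C)c(O)c(C)c1OC | intermediate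
8 | 2-methylpropanoyl chloride (isobutyryl chloride) | CC(C)C(=O)Cl | starting material
9 | 1-(2,4-dihydroxy-3-methylphenyl)-2-methylpropan-1-one | CC(C)C(=O)c1ccc(O)c(C)c1O | intermediate
10 | 1-[4-(benzyloxy)-2-hydroxy-3-methylphenyl]-2-methylpropan-1-one (not isolated) | CC(C)C(=O)c1ccc(OCc2ccccc2)c(C)c1O | intermediate
11 | 1-[4-(benzyloxy)-2-methoxy-3-methylphenyl]-2-methylpropan-1-one | CC(C)C(=O)c1ccc(OCc2ccccc2)c(C)c1OC | intermediate
12 | 1-(4-hydroxy-2-methoxy-3-methylphenyl)-2-methylpropan-1-one | CC(C)C(=O)c1ccc(O)c(C)c1OC | intermediate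
13 | 1-[5-(dimethylaminomethyl)-4-hydroxy-2-methoxy-3-methylphenyl]-2-methylpropan-1-one | CC(C)C(=O)c1cc(CN(C)C)c(O)c(C)c1OC | intermediate
14 | (R)-2-methylbutanoic acid | CC[C@@H](C)C(=O)O | starting material
15 | benzene-1,3,5-triol (phloroglucinol) | Oc1cc(O)cc(O)c1 | starting material
16 | (R)-2-methylbutanoyl chloride (not isolated) | CC[C@@H](C)C(=O)Cl | intermediate
17 | (R)-2-methyl-1-(2,4,6-trihydroxyphenyl)butan-1-one | CC[C@@H](C)C(=O)c1c(O)cc(O)cc1O | intermediate
18 | (5-acetyl-2-hydroxy-4-methoxy-3-methylphenyl)methyl-trimethylammonium iodide (not isolated) | CC(=O)c1cc(C[N+](C)(C)C)c(O)c(C)c1OC.[I-] | intermediate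
19 | (R)-1-[3-(5-acetyl-2-hydroxy-4-methoxy-3-methylbenzyl)-2,4,6-trihydroxyphenyl]-2-methylbutan-1-one | CC[C@@H](C)C(=O)c1c(O)cc(O)c(Cc2cc(C(C)=O)c(OC)c(C)c2O)c1O | intermediate
20 | [2-hydroxy-4-methoxy-3-methyl-5-(2-methylpropanoyl)phenyl]methyl-trimethylammonium iodide (not isolated) | CC(C)C(=O)c1cc(C[N+](C)(C)C)c(O)c(C)c1OC.[I-] | intermediate
21 | (R)-1-[3-(5-acetyl-2-hydroxy-4-methoxy-3-methylbenzyl)-2,4,6-trihydroxy-5-(2-hydroxy-5-isobutyryl-4-methoxy-3-methylbenzyl)phenyl]-2-methylbutan-1-one | CC[C@@H](C)C(=O)c1c(O)c(Cc2cc(C(C)=O)c(OC)c(C)c2O)c(O)c(Cc2cc(C(=O)C(C)C)c(OC)c(C)c2O)c1O | intermediate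
22 | pentaacetate of 21 (acetates on the C2, C4 and C6 oxygens of ring A, on the C2' oxygen of ring B and on the C2'' oxygen of ring C) | CC[C@@H](C)C(=O)c1c(OC(C)=O)c(Cc2cc(C(C)=O)c(OC)c(C)c2OC(C)=O)c(OC(C)=O)c(Cc2cc(C(=O)C(C)C)c(OC)c(C)c2OC(C)=O)c1OC(C)=O | intermediate
23 | pentaacetate 22 carrying trifluoroacetoxy groups on C6' and C6'' (not isolated) | CC[C@@H](C)C(=O)c1c(OC(C)=O)c(Cc2c(OC(=O)C(F)(F)F)c(C(C)=O)c(OC)c(C)c2OC(C)=O)c(OC(C)=O)c(Cc2c(OC(=O)C(F)(F)F)c(C(=O)C(C)C)c(OC)c(C)c2OC(C)=O)c1OC(C)=O | intermediate
24 | pentaacetate 22 carrying free hydroxyls on C6' and C6'' | CC[C@@H](C)C(=O)c1c(OC(C)=O)c(Cc2c(O)c(C(C)=O)c(OC)c(C)c2OC(C)=O)c(OC(C)=O)c(Cc2c(O)c(C(=O)C(C)C)c(OC)c(C)c2OC(C)=O)c1OC(C)=O | intermediate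
25 | (R)-1-[3-(3-acetyl-2,6-dihydroxy-4-methoxy-5-methylbenzyl)-2,4,6-trihydroxy-5-(2,6-dihydroxy-3-isobutyryl-4-methoxy-5-methylbenzyl)phenyl]-2-methylbutan-1-one (CNP0169975.1) | CC[C@@H](C)C(=O)c1c(O)c(Cc2c(O)c(C)c(OC)c(C(C)=O)c2O)c(O)c(Cc2c(O)c(C)c(OC)c(C(=O)C(C)C)c2O)c1O | target

**Count**

Total step count: 14.
Longest linear sequence: 9 steps (steps 1, 2, 3, 4, 10, 11, 12, 13, 14).

**Steps most likely to fail**

Step 13. Palladation of a C–H bond wedged between the acyl group and the methylene bridge may be slow, so that the sequence stalls after one hydroxylation or the oxidant turns on the benzylic bridges. The fallback brings the oxygen in before the rings are joined, where the same C–H bond has only a hydrogen neighbour. It sets out from benzyl ethers 5 and 11 (ring A partner 17 unchanged) and returns at target 25. Treating 5 with Pd(OAc)2/PhI(OCOCF3)2 in ClCH2CH2Cl should give 2-acetyl-5-(benzyloxy)-3-methoxy-4-methylphenyl trifluoroacetate F1, hydrolysed on aqueous work-up to 1-[4-(benzyloxy)-6-hydroxy-2-methoxy-3-methylphenyl]ethan-1-one F2. Hydrogenolysis (H2, Pd/C) then gives 1-(4,6-dihydroxy-2-methoxy-3-methylphenyl)ethan-1-one F3, whose single free ring position takes the Mannich reaction (HCHO, Me2NH) to 1-[5-(dimethylaminomethyl)-4,6-dihydroxy-2-methoxy-3-methylphenyl]ethan-1-one F4. Heating F4 with excess 17 in dioxane (loss of dimethylamine, quinone methide C-alkylation) gives the ring A–ring B dimer (R)-1-[3-(3-acetyl-2,6-dihydroxy-4-methoxy-5-methylbenzyl)-2,4,6-trihydroxyphenyl]-2-methylbutan-1-one F5. The same operations on 11 give 5-(benzyloxy)-3-methoxy-4-methyl-2-(2-methylpropanoyl)phenyl trifluoroacetate F6, 1-[4-(benzyloxy)-6-hydroxy-2-methoxy-3-methylphenyl]-2-methylpropan-1-one F7, 1-(4,6-dihydroxy-2-methoxy-3-methylphenyl)-2-methylpropan-1-one F8 and 1-[5-(dimethylaminomethyl)-4,6-dihydroxy-2-methoxy-3-methylphenyl]-2-methylpropan-1-one F9. Heating F9 with F5 joins the third ring and gives 25 directly, without acetates.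

Step 10. The acyl-deactivated phenolate may expel trimethylamine only slowly, leaving time for O-alkylation or for a second alkylation of ring A. The fallback replaces the base-mediated quinone methide route by an acid-mediated benzylation. It sets out from phenol 6 and returns at dimer 19. Blanc chloromethylation of 6 ((CH2O)n, conc. HCl, 45 °C), directed to C5 like the Mannich reaction, should give 1-[5-(chloromethyl)-4-hydroxy-2-methoxy-3-methylphenyl]ethan-1-one F10. This benzylic chloride alkylates excess 17 at carbon under ZnCl2 catalysis in dioxane (Friedel–Crafts benzylation) to give 19.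

Step 9. The AlCl3-activated acid chloride may lose configuration at its α-carbon through enolisation or ketene formation before it acylates. The fallback delivers the acyl group as a Weinreb amide to an aryllithium, so that no acylium-type species is formed. It sets out from 15 and 14 and returns at 17. Phloroglucinol 15 is converted (MOMCl, iPr2NEt, CH2Cl2) into 1,3,5-tris(methoxymethoxy)benzene F11, and acid 14 (MeNHOMe·HCl, EDC·HCl, iPr2NEt, CH2Cl2) into (R)-N-methoxy-N,2-dimethylbutanamide F12. Lithiation of F11 between two acetal oxygens (n-BuLi, THF, 0 °C) gives [2,4,6-tris(methoxymethoxy)phenyl]lithium F13, which adds to F12 at −78 °C and gives, after aqueous NH4Cl, (R)-2-methyl-1-[2,4,6-tris(methoxymethoxy)phenyl]butan-1-one F14. HCl in MeOH at 25 °C removes the three acetals and gives 17.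

**Further compounds**

F1 | step 13 | 2-acetyl-5-(benzyloxy)-3-methoxy-4-methylphenyl trifluoroacetate | CC(=O)c1c(OC(=O)C(F)(F)F)cc(OCc2ccccc2)c(C)c1OC
F2 | step 13 | 1-[4-(benzyloxy)-6-hydroxy-2-methoxy-3-methylphenyl]ethan-1-one | CC(=O)c1c(O)cc(OCc2ccccc2)c(C)c1OC
F3 | step 13 | 1-(4,6-dihydroxy-2-methoxy-3-methylphenyl)ethan-1-one | CC(=O)c1c(O)cc(O)c(C)c1OC
F4 | step 13 | 1-[5-(dimethylaminomethyl)-4,6-dihydroxy-2-methoxy-3-methylphenyl]ethan-1-one | CC(=O)c1c(O)c(CN(C)C)c(O)c(C)c1OC
F5 | step 13 | (R)-1-[3-(3-acetyl-2,6-dihydroxy-4-methoxy-5-methylbenzyl)-2,4,6-trihydroxyphenyl]-2-methylbutan-1-one | CC[C@@H](C)C(=O)c1c(O)cc(O)c(Cc2c(O)c(C(C)=O)c(OC)c(C)c2O)c1O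
F6 | step 13 | 5-(benzyloxy)-3-methoxy-4-methyl-2-(2-methylpropanoyl)phenyl trifluoroacetate | CC(C)C(=O)c1c(OC(=O)C(F)(F)F)cc(OCc2ccccc2)c(C)c1OC
F7 | step 13 | 1-[4-(benzyloxy)-6-hydroxy-2-methoxy-3-methylphenyl]-2-methylpropan-1-one | CC(C)C(=O)c1c(O)cc(OCc2ccccc2)c(C)c1OC
F8 | step 13 | 1-(4,6-dihydroxy-2-methoxy-3-methylphenyl)-2-methylpropan-1-one | CC(C)C(=O)c1c(O)cc(O)c(C)c1OC
F9 | step 13 | 1-[5-(dimethylaminomethyl)-4,6-dihydroxy-2-methoxy-3-methylphenyl]-2-methylpropan-1-one | CC(C)C(=O)c1c(O)c(CN(C)C)c(O)c(C)c1OC
F10 | step 10 | 1-[5-(chloromethyl)-4-hydroxy-2-methoxy-3-methylphenyl]ethan-1-one | CC(=O)c1cc(CCl)c(O)c(C)c1OC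
F11 | step 9 | 1,3,5-tris(methoxymethoxy)benzene | COCOc1cc(OCOC)cc(OCOC)c1
F12 | step 9 | (R)-N-methoxy-N,2-dimethylbutanamide | CC[C@@H](C)C(=O)N(C)OC
F13 | step 9 | [2,4,6-tris(methoxymethoxy)phenyl]lithium | [Li]c1c(OCOC)cc(OCOC)cc1OCOC
F14 | step 9 | (R)-2-methyl-1-[2,4,6-tris(methoxymethoxy)phenyl]butan-1-one | CC[C@@H](C)C(=O)c1c(OCOC)cc(OCOC)cc1OCOC
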